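## The problem

Quiquesetinerviusin A (29) is a trans-2-aryl-3-(acyloxymethyl)-2,3-dihydrobenzofuran. Ring A, a guaiacyl group, sits on C2; ring B is the benzo ring; the heterocycle between them is closed by the O1–C2 bond. Ring B carries four different substituents in a fixed order: O1 on C7a, methoxy on C7, C3 on C3a and, para to C7a, an (E)-3-acyloxyprop-1-enyl chain on C5. A synthesis must either buy this pattern or build it without ambiguity.

The two stereocentres, C2 (S) and C3 (R), are adjacent and trans. C2 is a benzylic ether carbon para to the ring-A oxygen and ionises easily, so it can be set last under control of C3 and need not be carried in defined form. C3 has no such help and needs an external controller.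

The molecule is fragile. Three free phenols are open to oxidation. The cinnamyl 4-hydroxybenzoate is an allylic ester that ionises with acid or zerovalent palladium and rules out hydrogenolysis. Both esters fall to hydride, organometallics and strong base, and a free ring-A phenol lets C2 open through a quinone methide under base. Since the two esters are identical, both can be put on a diol at the very end.

The feature that invites a benzannulation is the 1,2,3,5 pattern of ring B. Oxygen (C7a), methoxy (C7) and carbon (C3a) in a row, with a functional site at C5, is exactly what a 4-(alk-1-en-2-yl)-4-hydroxy-3-methoxycyclobutenone delivers. Its four ring carbons become C7a, C7, C6 and C5, and its two alkene carbons become C3a and C4.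

## Retrosynthesis

**Esters and phenols.** Target 29 is traced through its tris-silyl ether 28 to diol 24 and acid 27 (from 4-hydroxybenzoic acid 25) by cutting both ester C–O bonds. Putting both identical esters on at once is more economical than carrying either through the route, where hydride and organolithium steps would destroy them. The forward reaction must be neutral (carbodiimide), and one buffered fluoride treatment must then free all three phenols.

**The propenyl chain.** In 24 the bond from C5 to the chain is cut. Diol 24 comes from cinnamate 23 by hydride reduction, and 23 from aryl triflate 21 and methyl acrylate 22 by a Heck reaction. This cut is preferred over an olefination of a C5 aldehyde because the benzannulation leaves an oxygen, not a carbon, at C5. The Heck reaction must give the E alkene and tolerate a free primary alcohol.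

**The dihydrofuran ring.** Triflate 21 comes from phenol 20, and 20 is opened at O1–C2 to hydroquinone acetonide 18. Acid should strip the acetonide and ionise the benzylic C–O bond next to ring A. Only the C7a hydroxyl can reach the cation (the C5 hydroxyl is para, the primary alcohol would give an oxetane). C3 should direct the aryl group trans. This cut removes the need for a defined C2 in every earlier intermediate and leaves C5–OH as the only ring-B phenol, ready for triflation.

**Ring B (key disconnection).** The C4–C5 bond of 18 is cut, and with it the whole arene is traced to cyclobutenone 15. Thermal ring opening to a dienylketene and 6-pi closure rebuild the ring. The alternative of buying ring B as a brominated guaiacol would need a separate C5 handle and an arylacetic acid homologation. Here the ring, the C7a and C5 oxygens and the C7 methoxy group come from one squarate unit, and 15 has one ring and no arene in that half. The forward step must run without acid, base or oxygen.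

**Carbinol–alkene bond.** Cyclobutenone 15 is cut between the carbinol carbon and the alkene carbon into alkenyllithium 14 (from bromide 10) and 3-methoxycyclobut-3-ene-1,2-dione 13, made from dimethyl squarate 11. The nucleophile must attack the ketone carbonyl flanked by the methoxy-bearing carbon, not the vinylogous ester carbonyl. This regiochemistry fixes the whole substitution pattern of ring B.

**The C2–C3 bond and C3.** Bromide 10 is the acetonide of diol 9, which comes from aldol 8 by reduction. Aldol 8 is cut at C2–C3 into imide 6 (from 3-bromobut-3-enoic acid 3 and auxiliary 4) and aldehyde 2 (from vanillin 1). An auxiliary-controlled syn aldol sets C3 dependably; the carbinol centre formed alongside is erased later. An acetonide is chosen over two silyl ethers for three reasons: it cannot hand a silyl group to the neighbouring alkenyllithium, it goes on in one step, and the acid that closes the furan ring also removes it.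

## Roads not taken

**Alternative 1:** The cut is O1–C2, made oxidatively from the open diarylpropanol A2, (R)-2-(5-bromo-2-hydroxy-3-methoxyphenyl)-3-(4-hydroxy-3-methoxyphenyl)propan-1-ol. Constant-current electrolysis at graphite (LiClO4, acetonitrile, 2,6-lutidine) would turn the ring-A phenol into its para-quinone methide. The ring-B phenol then adds at C2 and gives the trans bromide A1, (2S,3R)-5-bromo-2-(4-hydroxy-3-methoxyphenyl)-3-(hydroxymethyl)-7-methoxy-2,3-dihydro-1-benzofuran.
- Merits: no protecting group on ring A; a reagent-free oxidation; ring B bought with its pattern and a bromine for the Heck reaction; C2 set by C3 as in the chosen plan; a sequence several steps shorter.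
- Weak points: A2 holds two guaiacol-type phenols of similar oxidation potential. The product A1 keeps the free ring-A phenol next to a now oxygenated benzylic C–H, so further oxidation toward the benzofuran or solvent adducts competes. C3 still needs an auxiliary.
- Comparison: in step count this road is better. The chosen plan offers in return a non-oxidative closure on a ring-A-protected substrate, where no chemoselectivity between two phenols is asked, at the price of the squarate chemistry.

**Alternative 2:** No ring is cut. The C2–aryl and C3–carboxyl bonds are made across C2=C3 of 7-methoxy-1-benzofuran-5-carbaldehyde A4. A cationic arylpalladium species from the diazonium salt A5 (Pd(O2CCF3)2, chiral pyridine-oxazoline ligand) would add to the furan double bond. Carbon monoxide insertion and methanolysis then give the ester, and DBU epimerises C3 to the trans ester A3, methyl (2S,3S)-5-formyl-7-methoxy-2-[3-methoxy-4-(triisopropylsilyloxy)phenyl]-2,3-dihydro-1-benzofuran-3-carboxylate.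
- Merits: the most convergent road; both centres from a catalyst; aldehyde and ester handles that one olefination and one hydride reduction would turn into the diol.
- Weak points: the arylpalladium species can take up carbon monoxide before the alkene. An enantioselective dearomative arylcarbonylation of a benzofuran is not an established reaction class, and its regiochemistry (aryl to C2) is not assured. The base epimerisation acts on a β-aryloxy ester, which can open by phenoxide elimination and reclose, scrambling C2 and eroding the enantiomeric purity.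
- Comparison: if it worked it would be the shortest route. The chosen plan rests only on known reaction types and does not make the trans relationship depend on base next to a leaving group.

**Alternative 3:** The C3–CH2 bond and the C2–O bond are cut from the (E)-stilbene A7, 4-bromo-2-methoxy-6-[(E)-2-[3-methoxy-4-(triisopropylsilyloxy)phenyl]ethenyl]phenyl acetate. Formaldehyde, activated by a confined chiral imidodiphosphorimidate acid, would be attacked by the alkene carbon next to ring B. The cation stabilised by ring A is caught by a second formaldehyde unit to give the dioxane A6, 4-bromo-2-methoxy-6-[(4R,5R)-4-[3-methoxy-4-(triisopropylsilyloxy)phenyl]-1,3-dioxan-5-yl]phenyl acetate. Deacetylation and acid would then close the furan ring as in the chosen plan.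
- Merits: catalytic asymmetric induction; an easily made stilbene; C3 and the hydroxymethyl carbon installed in one step; a short sequence.
- Weak points: 1,2-diaryl alkenes with an ortho substituent are far less reactive than the terminal styrenes for which such Prins reactions are secure. Two electron-rich arenes can be hydroxymethylated by activated formaldehyde. A very strong acid meets an aryl silyl ether.
- Comparison: in step count and in catalytic stereocontrol this road is better. The chosen plan offers a stoichiometric but dependable auxiliary for C3 and avoids face discrimination on a hindered stilbene.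

Key step: step 8

Assumption: the carbinol configuration made in the aldol (step 3) need not be relayed, because the ring closure of step 9 passes through a benzylic cation and C3 alone decides C2; auxiliary 4 and methyl acrylate 22 are counted as purchased.

Abbreviation used in the steps: Ar = 3-methoxy-4-(triisopropylsilyloxy)phenyl.

## Route

Step 1
Reactants: 1 vanillin
Product: 2 3-methoxy-4-(triisopropylsilyloxy)benzaldehyde
Conditions: i-Pr3SiCl, imidazole, DMF, rt
Reagents that add atoms: triisopropylsilyl chloride, CC(C)[Si](Cl)(C(C)C)C(C)C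
Why: O-silylation of a phenol; the bulky aryl silyl ether should survive borohydride, organolithium, heat and mild acid and fall to fluoride at the end.

Step 2
Reactants: 3 3-bromobut-3-enoic acid; 4 (S)-4-benzyl-1,3-oxazolidin-2-one
Product: 6 (S)-4-benzyl-3-(3-bromobut-3-enoyl)-1,3-oxazolidin-2-one, via mixed pivalic anhydride 5 (not isolated)
Conditions: t-BuCOCl, Et3N, THF, −20 °C; then LiCl, 4, −20 °C to rt
Reagents that add atoms: none
Why: N-acylation of an oxazolidinone through a mixed anhydride under the mild LiCl/amine protocol, which is used for β,γ-unsaturated acids because it avoids strong base and should leave the double bond and the vinyl bromide in place.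

Step 3
Reactants: 6 (S)-4-benzyl-3-(3-bromobut-3-enoyl)-1,3-oxazolidin-2-one; 2 3-methoxy-4-(triisopropylsilyloxy)benzaldehyde
Product: 8 (4S)-4-benzyl-3-[(2S,3S)-2-(1-bromoethenyl)-3-hydroxy-3-Ar-propanoyl]-1,3-oxazolidin-2-one, via boron enolate 7 (not isolated)
Conditions: n-Bu2BOTf, i-Pr2NEt, CH2Cl2, −78 to −40 °C; then 2, −78 to −20 °C; pH 7 buffer, MeOH, H2O2, 0 °C
Reagents that add atoms: none
Why: Evans syn aldol: soft enolisation gives the Z boron dienolate 7, which reacts at its alpha carbon through a closed chair transition state on the face away from the benzyl group of the auxiliary, setting both new centres syn (2S,3S). β,γ-Unsaturated acyl imides are known to react in this way at the alpha position, and the alpha centre becomes C3 of the target.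

Step 4
Reactants: 8 (4S)-4-benzyl-3-[(2S,3S)-2-(1-bromoethenyl)-3-hydroxy-3-Ar-propanoyl]-1,3-oxazolidin-2-one
Product: 9 (1S,2R)-2-(1-bromoethenyl)-1-Ar-propane-1,3-diol
Conditions: LiBH4, MeOH (1 equiv), THF, 0 °C
Reagents that add atoms: none
Why: Reductive cleavage of the N-acyl oxazolidinone to the primary alcohol with release of the auxiliary; vinyl bromide, aryl silyl ether and both stereocentres are inert to borohydride.

Step 5
Reactants: 9 (1S,2R)-2-(1-bromoethenyl)-1-Ar-propane-1,3-diol
Product: 10 (4S,5R)-5-(1-bromoethenyl)-4-Ar-2,2-dimethyl-1,3-dioxane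
Conditions: Me2C(OMe)2, PPTS (cat.), CH2Cl2, rt
Reagents that add atoms: 2,2-dimethoxypropane, COC(C)(C)OC
Why: Acetonide formation from a 1,3-diol by acetal exchange; the cyclic acetal is inert to t-BuLi, offers no silyl group for migration to the alkenyllithium, and is removed later by the acid that closes the furan ring.

Step 6
Reactants: 11 dimethyl squarate
Product: 13 3-methoxycyclobut-3-ene-1,2-dione, via hydroxycyclobutenone 12 (not isolated)
Conditions: LiAlH(Ot-Bu)3, THF, −78 °C; then 6 M HCl, CH2Cl2, 0 °C to rt
Reagents that add atoms: water, O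
Why: 1,2-Reduction of one carbonyl group by a bulky hydride, then acid-induced allylic transposition (hydroxyl leaves, water adds at the methoxy-bearing terminus, methanol is lost). This is the standard passage from dialkyl squarates to 3-alkoxycyclobutenediones.

Step 7
Reactants: 10 (4S,5R)-5-(1-bromoethenyl)-4-Ar-2,2-dimethyl-1,3-dioxane; 13 3-methoxycyclobut-3-ene-1,2-dione
Product: 15 4-hydroxy-3-methoxy-4-[1-[(4S,5R)-4-Ar-2,2-dimethyl-1,3-dioxan-5-yl]ethenyl]cyclobut-2-en-1-one (both carbinol epimers), via alkenyllithium 14 (not isolated)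
Conditions: t-BuLi (2 equiv), Et2O, −78 °C; then cannulated into 13, THF, −78 °C; aq NH4Cl
Reagents that add atoms: none
Why: Bromine–lithium exchange of a 2-bromoalk-1-ene and 1,2-addition of the alkenyllithium to a 3-alkoxycyclobutenedione. The reagent attacks the ketone carbonyl next to the methoxy-bearing carbon because the other carbonyl is a deactivated vinylogous ester. The carbinol centre forms without control, which is harmless since it becomes an arene carbon.

Step 8
Reactants: 15 4-hydroxy-3-methoxy-4-[1-[(4S,5R)-4-Ar-2,2-dimethyl-1,3-dioxan-5-yl]ethenyl]cyclobut-2-en-1-one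
Product: 18 2-methoxy-6-[(4S,5R)-4-Ar-2,2-dimethyl-1,3-dioxan-5-yl]benzene-1,4-diol, via dienylketene 16 (not isolated), via cyclohexadienone 17 (not isolated)
Conditions: degassed toluene, 110 °C, argon, base-washed glassware
Reagents that add atoms: none
Why: Moore-type ring expansion; the closest known reaction is the thermal conversion of 4-alkenyl-4-hydroxycyclobutenones into hydroquinones. Heat opens the strained ring by a conrotatory 4-pi electrocyclic cleavage of the carbonyl–carbinol bond to give dienylketene 16. The hydroxyl group, as the donor, rotates outward, which places the alkenyl group cis to the ketene. The ketene carbon then bonds to the terminal CH2 of the alkene in a disrotatory 6-pi electrocyclisation, forming the C4–C5 bond and cyclohexadienone 17, and two proton shifts give hydroquinone 18. Ring B closes by this single carbon–carbon bond, with the carbinol carbon as C7a, the methoxy carbon as C7, the carbonyl carbon as C5 and the alkene carbons as C3a and C4. No stereocentre is formed: the dioxane centres are insulated from the reacting pi system, and both carbinol epimers converge because that carbon becomes sp2. The step needs the outward rotation of hydroxyl, which the donor effect secures, and the right regiochemistry, which was fixed in step 7. It also needs the absence of acid (which would expel methanol to a cyclobutenedione) and of oxygen (which would take 18 to the quinone).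

Step 9
Reactants: 18 2-methoxy-6-[(4S,5R)-4-Ar-2,2-dimethyl-1,3-dioxan-5-yl]benzene-1,4-diol
Product: 20 (2S,3R)-3-(hydroxymethyl)-7-methoxy-2-Ar-2,3-dihydro-1-benzofuran-5-ol, via tetraol 19 (not isolated)
Conditions: TsOH·H2O (0.2 equiv), degassed MeCN–H2O (20:1), rt to 40 °C
Reagents that add atoms: none
Why: Acetal hydrolysis, then SN1 etherification: the benzylic carbinol next to the donor ring A ionises and the C7a hydroxyl captures the cation in a 5-exo closure. C3 sets C2 trans (the aryl group avoids the hydroxymethyl group, and the closure is reversible under acid), so the carbinol configuration of 18 does not matter; aryl silyl ethers tolerate this acid.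

Step 10
Reactants: 20 (2S,3R)-3-(hydroxymethyl)-7-methoxy-2-Ar-2,3-dihydro-1-benzofuran-5-ol
Product: 21 (2S,3R)-3-(hydroxymethyl)-7-methoxy-2-Ar-2,3-dihydro-1-benzofuran-5-yl trifluoromethanesulfonate
Conditions: PhNTf2, Et3N, CH2Cl2, 0 °C to rt
Reagents that add atoms: N-phenylbis(trifluoromethanesulfonimide), O=S(=O)(N(c1ccccc1)S(=O)(=O)C(F)(F)F)C(F)(F)F
Why: Phenol-selective triflation; the mild triflyl donor reacts with the phenoxide formed by the amine but not with the neutral primary alcohol.

Step 11
Reactants: 21 (2S,3R)-3-(hydroxymethyl)-7-methoxy-2-Ar-2,3-dihydro-1-benzofuran-5-yl trifluoromethanesulfonate; 22 methyl acrylate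
Product: 23 methyl (E)-3-[(2S,3R)-3-(hydroxymethyl)-7-methoxy-2-Ar-2,3-dihydro-1-benzofuran-5-yl]prop-2-enoate
Conditions: Pd(OAc)2 (5 mol %), dppp, Et3N, DMF, 80 °C
Reagents that add atoms: none
Why: Heck reaction of an aryl triflate with an acrylate; syn insertion and syn β-hydride elimination give the E alkene, and a chelating diphosphine is the usual choice for electron-rich aryl triflates.

Step 12
Reactants: 23 methyl (E)-3-[(2S,3R)-3-(hydroxymethyl)-7-methoxy-2-Ar-2,3-dihydro-1-benzofuran-5-yl]prop-2-enoate
Product: 24 (E)-3-[(2S,3R)-3-(hydroxymethyl)-7-methoxy-2-Ar-2,3-dihydro-1-benzofuran-5-yl]prop-2-en-1-ol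
Conditions: i-Bu2AlH (4 equiv), CH2Cl2, −78 to 0 °C
Reagents that add atoms: none
Why: 1,2-Reduction of an α,β-unsaturated ester to the allylic alcohol; alkene geometry and aryl silyl ether are retained, and the first equivalent is consumed by the free hydroxyl.

Step 13
Reactants: 25 4-hydroxybenzoic acid
Product: 27 4-(tert-butyldimethylsilyloxy)benzoic acid, via bis-silyl compound 26 (not isolated)
Conditions: t-BuMe2SiCl (2.2 equiv), imidazole, DMF, rt; then AcOH–THF–H2O, rt
Reagents that add atoms: tert-butyldimethylsilyl chloride, CC(C)(C)[Si](C)(C)Cl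
Why: Silylation of phenol and acid followed by selective hydrolysis of the far more labile silyl ester, the standard preparation of this acid.

Step 14
Reactants: 24 (E)-3-[(2S,3R)-3-(hydroxymethyl)-7-methoxy-2-Ar-2,3-dihydro-1-benzofuran-5-yl]prop-2-en-1-ol; 27 4-(tert-butyldimethylsilyloxy)benzoic acid (2.5 equiv)
Product: 28 [(2S,3R)-5-[(E)-3-[4-(tert-butyldimethylsilyloxy)benzoyl]oxyprop-1-enyl]-7-methoxy-2-Ar-2,3-dihydro-1-benzofuran-3-yl]methyl 4-(tert-butyldimethylsilyloxy)benzoate
Conditions: EDC·HCl, DMAP, CH2Cl2, 0 °C to rt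
Reagents that add atoms: none
Why: Steglich esterification of both primary alcohols with the same acid; the neutral conditions leave the aryl silyl ethers, the allylic position and the benzylic ether untouched.

Step 15
Reactants: 28 [(2S,3R)-5-[(E)-3-[4-(tert-butyldimethylsilyloxy)benzoyl]oxyprop-1-enyl]-7-methoxy-2-Ar-2,3-dihydro-1-benzofuran-3-yl]methyl 4-(tert-butyldimethylsilyloxy)benzoate
Product: 29 quiquesetinerviusin A
Conditions: n-Bu4NF, AcOH, THF, 0 °C
Reagents that add atoms: none
Why: Fluoride cleavage of the three aryl silyl ethers; buffering with acetic acid keeps the phenols protonated, so the esters should neither migrate nor cleave and C2 cannot open through a quinone methide.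

## Compound list

1 | vanillin | COc1cc(C=O)ccc1O | starting material
2 | 3-methoxy-4-(triisopropylsilyloxy)benzaldehyde | COc1cc(C=O)ccc1O[Si](C(C)C)(C(C)C)C(C)C | intermediate
3 | 3-bromobut-3-enoic acid | C=C(Br)CC(=O)O | starting material
4 | (S)-4-benzyl-1,3-oxazolidin-2-one | O=C1N[C@@H](Cc2ccccc2)CO1 | starting material
5 | 3-bromobut-3-enoic 2,2-dimethylpropanoic anhydride | C=C(Br)CC(=O)OC(=O)C(C)(C)C | intermediate
6 | (S)-4-benzyl-3-(3-bromobut-3-enoyl)-1,3-oxazolidin-2-one | C=C(Br)CC(=O)N1[C@@H](Cc2ccccc2)COC1=O | intermediate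
7 | (4S)-4-benzyl-3-[(1Z)-3-bromo-1-(dibutylboranyloxy)buta-1,3-dien-1-yl]-1,3-oxazolidin-2-one | CCCCB(CCCC)O/C(=C\C(Br)=C)N1[C@@H](Cc2ccccc2)COC1=O | intermediate
8 | (4S)-4-benzyl-3-[(2S,3S)-2-(1-bromoethenyl)-3-hydroxy-3-[3-methoxy-4-(triisopropylsilyloxy)phenyl]propanoyl]-1,3-oxazolidin-2-one | C=C(Br)[C@H](C(=O)N1[C@@H](Cc2ccccc2)COC1=O)[C@H](O)c3ccc(O[Si](C(C)C)(C(C)C)C(C)C)c(OC)c3 | intermediate
9 | (1S,2R)-2-(1-bromoethenyl)-1-[3-methoxy-4-(triisopropylsilyloxy)phenyl]propane-1,3-diol | C=C(Br)[C@H](CO)[C@H](O)c1ccc(O[Si](C(C)C)(C(C)C)C(C)C)c(OC)c1 | intermediate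
10 | (4S,5R)-5-(1-bromoethenyl)-4-[3-methoxy-4-(triisopropylsilyloxy)phenyl]-2,2-dimethyl-1,3-dioxane | C=C(Br)[C@@H]1COC(C)(C)O[C@@H]1c2ccc(O[Si](C(C)C)(C(C)C)C(C)C)c(OC)c2 | intermediate
11 | dimethyl squarate (3,4-dimethoxycyclobut-3-ene-1,2-dione) | COC1=C(OC)C(=O)C1=O | starting material
12 | 4-hydroxy-2,3-dimethoxycyclobut-2-en-1-one (racemic) | COC1=C(OC)C(O)C1=O | intermediate
13 | 3-methoxycyclobut-3-ene-1,2-dione | COC1=CC(=O)C1=O | intermediate
14 | [1-[(4S,5R)-4-[3-methoxy-4-(triisopropylsilyloxy)phenyl]-2,2-dimethyl-1,3-dioxan-5-yl]ethenyl]lithium | [Li]C(=C)[C@@H]1COC(C)(C)O[C@@H]1c2ccc(O[Si](C(C)C)(C(C)C)C(C)C)c(OC)c2 | intermediate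
15 | 4-hydroxy-3-methoxy-4-[1-[(4S,5R)-4-[3-methoxy-4-(triisopropylsilyloxy)phenyl]-2,2-dimethyl-1,3-dioxan-5-yl]ethenyl]cyclobut-2-en-1-one (both epimers at the ring carbinol carbon) | COC1=CC(=O)C1(O)C(=C)[C@@H]2COC(C)(C)O[C@@H]2c3ccc(O[Si](C(C)C)(C(C)C)C(C)C)c(OC)c3 | intermediate
16 | (3Z)-4-hydroxy-3-methoxy-5-[(4S,5R)-4-[3-methoxy-4-(triisopropylsilyloxy)phenyl]-2,2-dimethyl-1,3-dioxan-5-yl]hexa-1,3,5-trien-1-one | O=C=C/C(OC)=C(O)\C(=C)[C@@H]2COC(C)(C)O[C@@H]2c3ccc(O[Si](C(C)C)(C(C)C)C(C)C)c(OC)c3 | intermediate
17 | 4-hydroxy-3-methoxy-5-[(4S,5R)-4-[3-methoxy-4-(triisopropylsilyloxy)phenyl]-2,2-dimethyl-1,3-dioxan-5-yl]cyclohexa-2,4-dien-1-one | COC1=CC(=O)CC([C@@H]2COC(C)(C)O[C@@H]2c3ccc(O[Si](C(C)C)(C(C)C)C(C)C)c(OC)c3)=C1O | intermediate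
18 | 2-methoxy-6-[(4S,5R)-4-[3-methoxy-4-(triisopropylsilyloxy)phenyl]-2,2-dimethyl-1,3-dioxan-5-yl]benzene-1,4-diol | COc1cc(O)cc([C@@H]2COC(C)(C)O[C@@H]2c3ccc(O[Si](C(C)C)(C(C)C)C(C)C)c(OC)c3)c1O | intermediate
19 | 2-[(1S,2R)-1,3-dihydroxy-1-[3-methoxy-4-(triisopropylsilyloxy)phenyl]propan-2-yl]-6-methoxybenzene-1,4-diol | COc1cc(O)cc([C@H](CO)[C@H](O)c2ccc(O[Si](C(C)C)(C(C)C)C(C)C)c(OC)c2)c1O | intermediate
20 | (2S,3R)-3-(hydroxymethyl)-7-methoxy-2-[3-methoxy-4-(triisopropylsilyloxy)phenyl]-2,3-dihydro-1-benzofuran-5-ol | COc1cc([C@H]2Oc3c(OC)cc(O)cc3[C@@H]2CO)ccc1O[Si](C(C)C)(C(C)C)C(C)C | intermediate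
21 | (2S,3R)-3-(hydroxymethyl)-7-methoxy-2-[3-methoxy-4-(triisopropylsilyloxy)phenyl]-2,3-dihydro-1-benzofuran-5-yl trifluoromethanesulfonate | COc1cc([C@H]2Oc3c(OC)cc(OS(=O)(=O)C(F)(F)F)cc3[C@@H]2CO)ccc1O[Si](C(C)C)(C(C)C)C(C)C | intermediate
22 | methyl acrylate | C=CC(=O)OC | starting material
23 | methyl (E)-3-[(2S,3R)-3-(hydroxymethyl)-7-methoxy-2-[3-methoxy-4-(triisopropylsilyloxy)phenyl]-2,3-dihydro-1-benzofuran-5-yl]prop-2-enoate | COc1cc([C@H]2Oc3c(OC)cc(/C=C/C(=O)OC)cc3[C@@H]2CO)ccc1O[Si](C(C)C)(C(C)C)C(C)C | intermediate
24 | (E)-3-[(2S,3R)-3-(hydroxymethyl)-7-methoxy-2-[3-methoxy-4-(triisopropylsilyloxy)phenyl]-2,3-dihydro-1-benzofuran-5-yl]prop-2-en-1-ol | COc1cc([C@H]2Oc3c(OC)cc(/C=C/CO)cc3[C@@H]2CO)ccc1O[Si](C(C)C)(C(C)C)C(C)C | intermediate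
25 | 4-hydroxybenzoic acid | O=C(O)c1ccc(O)cc1 | starting material
26 | tert-butyldimethylsilyl 4-(tert-butyldimethylsilyloxy)benzoate | CC(C)(C)[Si](C)(C)OC(=O)c1ccc(O[Si](C)(C)C(C)(C)C)cc1 | intermediate
27 | 4-(tert-butyldimethylsilyloxy)benzoic acid | CC(C)(C)[Si](C)(C)Oc1ccc(C(=O)O)cc1 | intermediate
28 | [(2S,3R)-5-[(E)-3-[4-(tert-butyldimethylsilyloxy)benzoyl]oxyprop-1-enyl]-7-methoxy-2-[3-methoxy-4-(triisopropylsilyloxy)phenyl]-2,3-dihydro-1-benzofuran-3-yl]methyl 4-(tert-butyldimethylsilyloxy)benzoate | COc1cc([C@H]2Oc3c(OC)cc(/C=C/COC(=O)c4ccc(O[Si](C)(C)C(C)(C)C)cc4)cc3[C@@H]2COC(=O)c2ccc(O[Si](C)(C)C(C)(C)C)cc2)ccc1O[Si](C(C)C)(C(C)C)C(C)C | intermediate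
29 | quiquesetinerviusin A, [(2S,3R)-2-(4-hydroxy-3-methoxyphenyl)-5-[(E)-3-(4-hydroxybenzoyl)oxyprop-1-enyl]-7-methoxy-2,3-dihydro-1-benzofuran-3-yl]methyl 4-hydroxybenzoate | COc1cc([C@H]2Oc3c(OC)cc(/C=C/COC(=O)c4ccc(O)cc4)cc3[C@@H]2COC(=O)c2ccc(O)cc2)ccc1O | target

## Step count and least certain steps

Total: 15 steps. Longest linear sequence: 12 steps (1, 3, 4, 5, 7, 8, 9, 10, 11, 12, 14, 15).

**Step 8 (key step).** Three things are most likely to go wrong: loss of methanol from 15 on traces of acid (collapse to an alkenylcyclobutenedione), capture of the ketene by the free hydroxyl if some of it rotates inward (lactonisation), and air oxidation of the electron-rich hydroquinone during isolation. The fallback caps the hydroxyl before heating. It sets out from 15: silylation with N-(trimethylsilyl)imidazole should give 3-methoxy-4-[1-[(4S,5R)-4-Ar-2,2-dimethyl-1,3-dioxan-5-yl]ethenyl]-4-(trimethylsilyloxy)cyclobut-2-en-1-one F1. Thermolysis of F1 in toluene should give the mono-silylated hydroquinone 3-methoxy-5-[(4S,5R)-4-Ar-2,2-dimethyl-1,3-dioxan-5-yl]-4-(trimethylsilyloxy)phenol F2, which can neither lactonise nor oxidise to a quinone. Under the acid of step 9, F2 loses the silyl group and the acetonide and closes the furan ring, coming back to the route at 20.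

**Step 3.** The brominated dienolate may lose hydrogen bromide toward an allenoyl imide, or the double bond may drift into conjugation during acylation and enolisation; either would cut yield and facial selectivity. The fallback introduces the bromine after the aldol. It sets out from 4 and 2:
- Acylation of 4 with commercial but-3-enoic acid gives (S)-4-benzyl-3-(but-3-enoyl)-1,3-oxazolidin-2-one F3.
- The same boron aldol with 2 gives (4S)-4-benzyl-3-[(2S,3S)-2-ethenyl-3-hydroxy-3-Ar-propanoyl]-1,3-oxazolidin-2-one F4.
- LiBH4 gives (1S,2R)-2-ethenyl-1-Ar-propane-1,3-diol F5, and acetal exchange gives (4S,5R)-5-ethenyl-4-Ar-2,2-dimethyl-1,3-dioxane F6.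
- PhSeBr in acetonitrile at room temperature (thermodynamic Markovnikov adduct) gives (4S,5R)-5-[1-bromo-2-(phenylselanyl)ethyl]-4-Ar-2,2-dimethyl-1,3-dioxane F7.
- Oxidation with H2O2 and selenoxide syn-elimination toward the bromine-bearing carbon returns to the route at 10.

**Step 7.** The exchange may be incomplete, the alkenyllithium may be destroyed by the tert-butyl bromide formed beside it, or surplus t-BuLi may add to the dione; each would waste the advanced bromide. The fallback generates the same nucleophile from an isolable stannane. It sets out from 10: stannylation with Me3SnSnMe3 and Pd(PPh3)4 in toluene should give trimethyl[1-[(4S,5R)-4-Ar-2,2-dimethyl-1,3-dioxan-5-yl]ethenyl]stannane F8. Tin–lithium exchange of F8 with one equivalent of MeLi in THF at −78 °C gives 14 with no alkyl halide and no excess alkyllithium, coming back to the route at 14.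

**Step 9.** The benzylic cation may alkylate the very electron-rich hydroquinone ring of a second molecule instead of being captured by the C7a hydroxyl. The hydroquinone may oxidise. Prolonged acid may erode C3 through reversible loss of its proton from the cation. The fallback deactivates ring B first. It sets out from 18: triflation with PhNTf2 and Et3N should take the unhindered C5 hydroxyl selectively (the C7a hydroxyl is flanked by methoxy and the branched chain) and give 4-hydroxy-3-methoxy-5-[(4S,5R)-4-Ar-2,2-dimethyl-1,3-dioxan-5-yl]phenyl trifluoromethanesulfonate F9. The acid of step 9 applied to F9 removes the acetonide and closes the furan ring on a ring that no longer oxidises or alkylates readily, coming back to the route at 21.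

## Further compounds

F1 | step 8 | 3-methoxy-4-[1-[(4S,5R)-4-[3-methoxy-4-(triisopropylsilyloxy)phenyl]-2,2-dimethyl-1,3-dioxan-5-yl]ethenyl]-4-(trimethylsilyloxy)cyclobut-2-en-1-one | COC1=CC(=O)C1(O[Si](C)(C)C)C(=C)[C@@H]2COC(C)(C)O[C@@H]2c3ccc(O[Si](C(C)C)(C(C)C)C(C)C)c(OC)c3
F2 | step 8 | 3-methoxy-5-[(4S,5R)-4-[3-methoxy-4-(triisopropylsilyloxy)phenyl]-2,2-dimethyl-1,3-dioxan-5-yl]-4-(trimethylsilyloxy)phenol | COc1cc(O)cc([C@@H]2COC(C)(C)O[C@@H]2c3ccc(O[Si](C(C)C)(C(C)C)C(C)C)c(OC)c3)c1O[Si](C)(C)C
F3 | step 3 | (S)-4-benzyl-3-(but-3-enoyl)-1,3-oxazolidin-2-one | C=CCC(=O)N1[C@@H](Cc2ccccc2)COC1=O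
F4 | step 3 | (4S)-4-benzyl-3-[(2S,3S)-2-ethenyl-3-hydroxy-3-[3-methoxy-4-(triisopropylsilyloxy)phenyl]propanoyl]-1,3-oxazolidin-2-one | C=C[C@H](C(=O)N1[C@@H](Cc2ccccc2)COC1=O)[C@H](O)c3ccc(O[Si](C(C)C)(C(C)C)C(C)C)c(OC)c3
F5 | step 3 | (1S,2R)-2-ethenyl-1-[3-methoxy-4-(triisopropylsilyloxy)phenyl]propane-1,3-diol | C=C[C@H](CO)[C@H](O)c1ccc(O[Si](C(C)C)(C(C)C)C(C)C)c(OC)c1
F6 | step 3 | (4S,5R)-5-ethenyl-4-[3-methoxy-4-(triisopropylsilyloxy)phenyl]-2,2-dimethyl-1,3-dioxane | C=C[C@@H]1COC(C)(C)O[C@@H]1c2ccc(O[Si](C(C)C)(C(C)C)C(C)C)c(OC)c2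
F7 | step 3 | (4S,5R)-5-[1-bromo-2-(phenylselanyl)ethyl]-4-[3-methoxy-4-(triisopropylsilyloxy)phenyl]-2,2-dimethyl-1,3-dioxane (both epimers at the bromine-bearing carbon) | BrC(C[Se]c1ccccc1)[C@@H]2COC(C)(C)O[C@@H]2c3ccc(O[Si](C(C)C)(C(C)C)C(C)C)c(OC)c3
F8 | step 7 | trimethyl[1-[(4S,5R)-4-[3-methoxy-4-(triisopropylsilyloxy)phenyl]-2,2-dimethyl-1,3-dioxan-5-yl]ethenyl]stannane | C=C([Sn](C)(C)C)[C@@H]1COC(C)(C)O[C@@H]1c2ccc(O[Si](C(C)C)(C(C)C)C(C)C)c(OC)c2
F9 | step 9 | 4-hydroxy-3-methoxy-5-[(4S,5R)-4-[3-methoxy-4-(triisopropylsilyloxy)phenyl]-2,2-dimethyl-1,3-dioxan-5-yl]phenyl trifluoromethanesulfonate | COc1cc(OS(=O)(=O)C(F)(F)F)cc([C@@H]2COC(C)(C)O[C@@H]2c3ccc(O[Si](C(C)C)(C(C)C)C(C)C)c(OC)c3)c1O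
A1 | alternative 1 | (2S,3R)-5-bromo-2-(4-hydroxy-3-methoxyphenyl)-3-(hydroxymethyl)-7-methoxy-2,3-dihydro-1-benzofuran | COc1cc([C@H]2Oc3c(OC)cc(Br)cc3[C@@H]2CO)ccc1O
A2 | alternative 1 | (R)-2-(5-bromo-2-hydroxy-3-methoxyphenyl)-3-(4-hydroxy-3-methoxyphenyl)propan-1-ol | COc1cc(C[C@@H](CO)c2cc(Br)cc(OC)c2O)ccc1O
A3 | alternative 2 | methyl (2S,3S)-5-formyl-7-methoxy-2-[3-methoxy-4-(triisopropylsilyloxy)phenyl]-2,3-dihydro-1-benzofuran-3-carboxylate | COc1cc([C@H]2Oc3c(OC)cc(C=O)cc3[C@@H]2C(=O)OC)ccc1O[Si](C(C)C)(C(C)C)C(C)C
A4 | alternative 2 | 7-methoxy-1-benzofuran-5-carbaldehyde | COc1cc(C=O)cc2ccoc12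
A5 | alternative 2 | 3-methoxy-4-(triisopropylsilyloxy)benzenediazonium tetrafluoroborate | COc1cc([N+]#N)ccc1O[Si](C(C)C)(C(C)C)C(C)C.F[B-](F)(F)F
A6 | alternative 3 | 4-bromo-2-methoxy-6-[(4R,5R)-4-[3-methoxy-4-(triisopropylsilyloxy)phenyl]-1,3-dioxan-5-yl]phenyl acetate | COc1cc([C@@H]2OCOC[C@H]2c2cc(Br)cc(OC)c2OC(C)=O)ccc1O[Si](C(C)C)(C(C)C)C(C)C
A7 | alternative 3 | 4-bromo-2-methoxy-6-[(E)-2-[3-methoxy-4-(triisopropylsilyloxy)phenyl]ethenyl]phenyl acetate | COc1cc(/C=C/c2cc(Br)cc(OC)c2OC(C)=O)ccc1O[Si](C(C)C)(C(C)C)C(C)C
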